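Ring carbons are numbered C1–C16 in the order in which they appear in the target SMILES: C1 bears the exocyclic methylene, C4 the propionate, C5 the angular methyl, C9 a methyl, C10 the acetate, C12/C13 the epoxide, C14 the hydroxyl, and C16 is the ring-fusion CH. Substituents are named by the carbon that bears them.

## Analysis of the target

The target is a trinervitane-type diterpenoid. A cis-fused hydrindane (six-membered ring C1–C2–C3–C4–C5–C16, five-membered ring C5–C6–C7–C8–C16) is bridged from C2 to C8 by the chain C15–C14–C13–C12–C11–C10–C9, so that an eleven-membered ring shares C2, C1, C16 and C8 with the bicycle. There are ten stereocentres (2R,4S,5S,8R,9S,10S,12S,13S,14R,16S in this numbering). On the six-membered ring the C4 oxygen, the C5 methyl, the C16 hydrogen and the C2–C15 bond lie on one face and the five-membered ring on the other. C8–H is cis to C16–H, so the chain leaves C8 on the side of the six-membered ring. The chain carries the C9 methyl, the C10 acetate, a trans 12,13-epoxide and the free C14 hydroxyl, which is threo to the epoxide oxygen. Sensitive groups are the epoxy alcohol (acid, Lewis acid, base-induced epoxide migration), two different esters that must not migrate to the free hydroxyl, and the C1 methylene flanked by two tertiary allylic CH groups. The difficulties are the quaternary C5 next to the oxygenated C4 inside a cis ring fusion, the medium ring, and three oxygens that must end up differently substituted. The strategy rests on one feature of the six-membered ring: C4–O and the sp2 carbon C1 stand 1,4 to each other, with C5–CH3 and C16–H cis and on the face of the C4 oxygen. A one-carbon lactone bridge from the C4 oxygen to C1 encodes exactly this pattern, which is the adduct of a 2-pyrone with a cyclopentenone.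

## Retrosynthetic reasoning

**Epoxide (32 to 31).** The C12–O and C13–O bonds are cut last. The epoxy alcohol is the most fragile unit, and made in the final step it meets no later reagent. The forward step is a hydroxyl-assisted peracid epoxidation of allylic alcohol 31. It has to prefer the trisubstituted C12=C13 over the C1 methylene and attack the outer face of the olefin in the eleven-membered ring.

**C1 methylene and C14 silyl ether (31 to 30 to 29).** The C1=CH2 bond is traced to the C1 ketone of 29. The ketone is flanked by the epimerisable C2 and C16, so a non-basic methylenation is needed. It is run while C14 is still a silyl ether and before any epoxide exists.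

**C7–C8 saturation (29 to 28 to 27).** The C8–H bond is made by hydrogenating the C7=C8 olefin of 27 on the convex face of the cyclopentene. The C10 hydroxyl is acetylated first (28) so that it cannot steer the catalyst to the wrong face. This also installs the acetate of the target.

**Eleven-membered ring (27 to 26).** The ring is cut at C9–C10. A carbonyl-ene reaction between the C10 aldehyde and the Z ethylidene on C8 forms this bond, creates C9 and C10 together, and needs no activating group on either partner. Other cuts of the ring would require extra functionality that has to be removed afterwards.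

**Side chain (26 back to 15 and 21).** The aldehyde 26 comes from PMB ether 24 through alcohol 25. The C14 stereocentre comes from a catalyst-controlled reduction of enone 22, giving alcohol 23. The C13–C14 bond is cut to thioester 15 and alkenylstannane 21. A neutral acyl–alkenyl coupling is chosen because the C1 ketone and the C4 propionate rule out polar organometallic additions. Stannane 21 is traced through iodide 19 and ether 17 to alkynol 16.

**C2–C15 (15 to 10 and 13).** Conjugate reduction of enone 10 gives the C1/C2 enolate 14 regiospecifically, away from the more acidic C16 side. Alkylation with bromothioester 13 attaches C15 and C14 in one step. The C2=C3 olefin left by the cycloaddition is what makes this regiocontrol possible.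

**Unmasking C1 (10 to 9 to 8 to 7).** The propionate is put on the C4 hydroxyl of 9. The C1 ketone of 9 arises by oxidative decarboxylation of α-hydroxy acid 8, and 8 by hydrolysis of the lactone bridge of 7. The bridge has then done its work of holding the C4 oxygen and the masked C1 ketone on the face of the C5 methyl.

**C8=C9 (7 to 4 and 5, 4 to 3).** The ethylidene is installed by a Wittig reaction while C1 is still masked in the lactone. Once C1 is a ketone, C16 would sit between two carbonyl groups and the C8 ketone could no longer be olefinated. The C1 hydroxyl of 3 is silylated (4) so that the β-hydroxy ketone cannot undergo retro-aldol cleavage under the basic ylide.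

**Key disconnection (3 to 1 and 2).** The C4–C5 and C1–C16 bonds are cut. The forward reaction is the base-catalysed cycloaddition of the dienolate of 1 with 2. It creates C1, C4, C5 and C16 in one step from two purchased compounds.

## Alternatives that were turned down

**Alternative 1: ring contraction of a macrolactone by Ireland–Claisen rearrangement.**
- Disconnection: C8–C9, traced back to an ester between an oxygen on C6 and the acyl carbon next to C9 in the fifteen-membered lactone A1.
- Forward key step: the silyl ketene acetal of A1 rearranges through the allylic unit O–C6–C7=C8. The new C8–C9 bond contracts the lactone to the eleven-membered carbocycle A2, which carries a carboxyl group on C9 and a C6=C7 olefin.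
- For: macrolactonisation is one of the most dependable large-ring closures, and the strained ring is then reached by an exergonic sigmatropic step. The suprafacial shift relays the C6 configuration to C8. On this point it is stronger than the chosen route, where C8 has to wait for a hydrogenation.
- Against: C9 arrives as CO2H and must be reduced to CH3 in several steps next to the C10 oxygen. The C6=C7 olefin still has to be hydrogenated beside C12=C13. The ketene acetal geometry in a large ring and the chair/boat choice, which together decide C9, are not secured. The bicyclic core of A1, with an additional C6 oxygen and a C7=C8 olefin, is presupposed, and four kinds of protecting group are carried.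
- Comparison: the chosen strategy builds that core, with four stereocentres, in one catalytic step and reaches the ring closure with fewer functional-group interconversions.

**Alternative 2: transannular Heck cyclisation in a thirteen-membered ring.**
- Disconnection: C1–C2, so the six-membered ring is the last carbocycle to form.
- Forward key step: zerovalent palladium (from Pd(OAc)2, PPh3 and Ag2CO3) inserts into the C1–Br bond of the macrocycle A3. The alkenylpalladium adds 6-exo across C2=C15, and β-hydride elimination toward C14 gives the enone A4.
- For: the C1 methylene is delivered without a separate olefination. On this point it is stronger than the chosen route, which must methylenate a hindered ketone. The six-membered ring and the medium ring appear in a single step.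
- Against: A3 is itself a thirteen-membered ring with six stereocentres, so the macrocyclisation problem is only moved. The configuration at C2 depends on the conformation of a flexible ring. The alkylpalladium on C15 can also eliminate toward C2. The C14 ketone of A4 must then be reduced and the enone epoxidised in the threo sense, which is the unfavourable sense for hydride reduction of epoxy ketones.
- Comparison: the chosen strategy sets C2 on a rigid bicycle, where steric and thermodynamic preference agree, and brings in C14 under catalyst control.

**Alternative 3: carbonyl-ene macrocyclisation at the side-chain ethylidene.**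
- Disconnection: C9–C10.
- Forward key step: Me2AlCl promotes the ene reaction of aldehyde A5 with the Z ethylidene on C8. A hydrogen moves from C7 to oxygen, and the macrocyclic alcohol A6 with a C7=C8 olefin results.
- For: the medium ring, C9 and C10 are formed together from an aldehyde and an olefin that a Wittig reaction supplies. On the ring closure itself this alternative is exactly as strong as the chosen plan: A5 and A6 are identical with 26 and 27, and the chosen route uses this closure as its step 17.
- Against, as the strategy-defining step: it leaves open where the cis-hydrindane with C4–O, quaternary C5 and C16 comes from. It places the least precedented step at the end of the sequence, and the new C7=C8 olefin has to be hydrogenated beside C12=C13.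
- Comparison: the chosen strategy puts its strategic weight on the early step that builds the core and its four stereocentres, and treats the ene closure as a tactical step with a fallback.

Key step: step 1

Assumption: the quinidine-derived thiourea base (commercial, or two steps from quinidine) is taken to favour the enantiomer drawn for 3; its quinine-derived pseudoenantiomer would be used otherwise. As a catalyst it carries no compound number.

## Route

Step 1
Reactants: 1 3-hydroxy-2H-pyran-2-one; 2 3-methylcyclopent-2-en-1-one
Product: 3 endo lactone-bridged cycloadduct (C1 hydroxyl; C8 ketone)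
Conditions: quinidine-derived 9-amino-9-deoxy-epi thiourea (Ar = 3,5-(CF3)2C6H3, 10 mol %), 2 in excess, EtOAc, 0 °C → rt, no heating
Reagents that add atoms: none
Why: The quinuclidine nitrogen deprotonates the 3-hydroxyl of 1 and holds the dienolate as a chiral ion pair while the thiourea hydrogen-bonds the carbonyl of 2. The dienolate terminus remote from the oxido group (future C4) bonds to the β-carbon of 2 (C5) and the oxido-bearing terminus (future C1) to the α-carbon (C16), either as one asynchronous [4+2] event or as Michael addition followed by 6-exo-trig aldol closure. The closest known reaction type is the amine-base-catalysed Diels–Alder reaction of 3-hydroxy-2-pyrones with enones and acrylates, including its cinchona-catalysed asymmetric form. The ring that closes is the cyclohexene C1–C2–C3–C4–C5–C16, by [4+2] across the pyrone diene, which turns the pyranone into the lactone bridge of a bicyclo[2.2.2]octene. C5 and C16 are cis because the ring olefin of 2 adds suprafacially; endo orientation of the cyclopentanone under C2=C3 puts C5–CH3 and C16–H on the side of the lactone bridge, so C4–O, C5–CH3 and C16–H are cis; C1 and C4 are bridgeheads fixed by the diene face attacked. The absolute configuration comes from the catalyst, which shields one face of the bound dienolate. The step needs regiocontrol (given by the dienolate polarisation), endo over exo selectivity and retention of CO2 (given by the low temperature). The β,β-disubstituted enone is a weaker acceptor than those used so far, which is why 2 is taken in excess with a catalyst that activates its carbonyl.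

Step 2
Reactants: 3 endo lactone-bridged cycloadduct
Product: 4 C1 trimethylsilyl ether of the cycloadduct
Conditions: N-(trimethylsilyl)imidazole, CH2Cl2, rt
Reagents that add atoms: N-(trimethylsilyl)imidazole, C[Si](C)(C)n1ccnc1
Why: Silylation of the tertiary bridgehead hydroxyl under neutral conditions; it blocks retro-aldol cleavage of the C1–C16 bond (β-hydroxy ketone) in the basic step that follows.

Step 3
Reactants: 4 C1 trimethylsilyl ether of the cycloadduct; 5 ethyltriphenylphosphonium bromide
Product: 7 silylated lactone bearing the Z ethylidene at C8, via ethylidenetriphenylphosphorane 6 (not isolated)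
Conditions: 5, NaN(SiMe3)2, THF, 0 °C; then 4, 0 °C → rt
Reagents that add atoms: none
Why: Wittig reaction of a non-stabilised ylide at the only ketone; as with other hindered cyclopentanones the methyl should end up cis to the more substituted α-carbon C16 (Z), β-elimination of the silyloxy group is impossible at the bridgehead, and the ring fusion keeps C16 cis.

Step 4
Reactants: 7 silylated lactone bearing the Z ethylidene at C8
Product: 8 α-hydroxy acid with free C4 hydroxyl
Conditions: LiOH·H2O, THF/MeOH/H2O, 0 °C → rt; then 1 M HCl to pH 3
Reagents that add atoms: water, O
Why: Saponification of the strained bridged lactone by acyl–oxygen cleavage, so C4 keeps its configuration; the tertiary trimethylsilyl ether is lost in the basic methanol and on acidification.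

Step 5
Reactants: 8 α-hydroxy acid with free C4 hydroxyl
Product: 9 cis-fused 4-hydroxy enone (C1 ketone; C2=C3)
Conditions: Pb(OAc)4, CH2Cl2, 0 °C
Reagents that add atoms: none
Why: Oxidative decarboxylation of an α-hydroxy acid by tetravalent lead through a cyclic lead ester; loss of CO2 gives the C1 ketone in conjugation with C2=C3, and the quaternary C5 prevents any aromatisation or elimination of the C4 hydroxyl.

Step 6
Reactants: 9 cis-fused 4-hydroxy enone
Product: 10 enone C4 propionate
Conditions: propionic anhydride, pyridine, DMAP (cat.), CH2Cl2, 0 °C
Reagents that add atoms: propionic anhydride, CCC(=O)OC(=O)CC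
Why: Acylation of the secondary allylic alcohol installs the propionate of the target; the mild amine base and low temperature are chosen because C16–H is both α to the ketone and allylic to the ethylidene.

Step 7
Reactants: 11 bromoacetyl bromide; 12 ethanethiol
Product: 13 S-ethyl 2-bromoethanethioate
Conditions: pyridine, CH2Cl2, −20 → 0 °C
Reagents that add atoms: none
Why: Acylation of the thiol by the acyl bromide, which at low temperature is much faster than displacement of the α-bromide.

Step 8
Reactants: 10 enone C4 propionate; 13 S-ethyl 2-bromoethanethioate
Product: 15 C2-alkylated ketone thioester (C15 on the face of C16–H), via lithium C1–C2 enolate 14 (not isolated)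
Conditions: LiBH(s-Bu)3 (L-Selectride, 1.05 equiv), THF, −78 °C; then 13, −78 → −40 °C
Reagents that add atoms: none
Why: Reductive alkylation: conjugate hydride addition to the β-unsubstituted enone gives the C1/C2 enolate regiospecifically, and SN2 displacement at the activated bromomethyl carbon is fast enough to precede proton transfer; the electrophile should enter C2 anti to the C16–C8 bond, whose Z-ethylidene methyl lies over the other face, and the resulting equatorial C2 substituent is also the thermodynamically preferred one.

Step 9
Reactants: 16 pent-3-yn-1-ol
Product: 17 pent-3-ynyl 4-methoxybenzyl ether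
Conditions: NaH, 4-methoxybenzyl chloride, Bu4NI (cat.), THF/DMF, 0 °C → rt
Reagents that add atoms: 4-methoxybenzyl chloride, COc1ccc(CCl)cc1
Why: Williamson etherification; the PMB group can later be removed oxidatively in the presence of silyl ether, esters and ketone.

Step 10
Reactants: 17 pent-3-ynyl 4-methoxybenzyl ether
Product: 19 E-4-iodopent-3-enyl 4-methoxybenzyl ether, via alkenylzirconocene chloride 18 (not isolated)
Conditions: Cp2Zr(H)Cl (slight excess), THF, rt → 40 °C; then I2, 0 °C
Reagents that add atoms: iodine, II
Why: Syn hydrozirconation; with a slight excess of the hydride the metal equilibrates to the less hindered, methyl-bearing alkyne carbon, and iodinolysis with retention gives the E iodide in which the methyl is cis to the chain.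

Step 11
Reactants: 19 E-4-iodopent-3-enyl 4-methoxybenzyl ether
Product: 21 E-alkenyl tributylstannane, via alkenyllithium 20 (not isolated)
Conditions: t-BuLi (2 equiv), Et2O, −78 °C; then Bu3SnCl, −78 °C → rt
Reagents that add atoms: tributyltin chloride, CCCC[Sn](Cl)(CCCC)CCCC
Why: Iodine–lithium exchange and stannylation both proceed with retention of olefin geometry.

Step 12
Reactants: 15 C2-alkylated ketone thioester; 21 E-alkenyl tributylstannane
Product: 22 enone with C14 ketone and E C12=C13
Conditions: Pd2(dba)3 (cat.), P(2-furyl)3, CuO2PPh2 (1.3 equiv), THF, rt → 45 °C
Reagents that add atoms: none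
Why: Liebeskind–Srogl-type coupling of a thioester with an organostannane under neutral conditions: the thiophilic copper salt activates the C–S bond and palladium transfers the alkenyl group with retention, leaving the C1 ketone, the propionate and the base-sensitive C16–H untouched.

Step 13
Reactants: 22 enone with C14 ketone
Product: 23 allylic alcohol with 14R configuration
Conditions: (S)-2-methyl-CBS-oxazaborolidine (0.3 equiv), catecholborane, toluene, −78 °C
Reagents that add atoms: none
Why: Corey–Bakshi–Shibata reduction; the α-methyl alkenyl group acts as the large substituent and the C15 methylene as the small one, which with the S catalyst gives 14R, while the C1 ketone, flanked by two tertiary carbons, should react much more slowly.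

Step 14
Reactants: 23 allylic alcohol with 14R configuration
Product: 24 C14 tert-butyldimethylsilyl ether
Conditions: TBSOTf, 2,6-lutidine, CH2Cl2, −78 °C
Reagents that add atoms: tert-butyldimethylsilyl triflate, CC(C)(C)[Si](C)(C)OS(=O)(=O)C(F)(F)F
Why: Silylation of the hindered secondary allylic alcohol; at −78 °C with the weak pyridine base the ketone is not converted into an enol silyl ether.

Step 15
Reactants: 24 C14 tert-butyldimethylsilyl ether
Product: 25 C10 primary alcohol
Conditions: DDQ, CH2Cl2/pH 7 buffer, 0 °C
Reagents that add atoms: none
Why: Oxidative cleavage of the PMB ether through its benzylic oxocarbenium ion; silyl ether, esters and trisubstituted olefins are inert at 0 °C.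

Step 16
Reactants: 25 C10 primary alcohol
Product: 26 C10 aldehyde
Conditions: Dess–Martin periodinane, NaHCO3, CH2Cl2, 0 °C; used at once
Reagents that add atoms: none
Why: Buffered Dess–Martin oxidation gives the β,γ-unsaturated aldehyde without acid or base that would move C12=C13 into conjugation.

Step 17
Reactants: 26 C10 aldehyde
Product: 27 tricyclic homoallylic alcohol (C9–C10 closed; C7=C8)
Conditions: Me2AlCl (3 equiv), CH2Cl2, −78 → −30 °C, slow addition at high dilution
Reagents that add atoms: none
Why: Lewis-acid-promoted intramolecular carbonyl-ene reaction: the tether from C2 lets the aldehyde reach C9 of the Z ethylidene only on the face on which the six-membered ring lies, the C7 hydrogen on that face moves to oxygen (C16–H lies on the other face), and with C11 pointing back toward C2 in the cyclic transition state C9 and C10 should form as 9S,10S.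

Step 18
Reactants: 27 tricyclic homoallylic alcohol
Product: 28 C10 acetate
Conditions: acetic anhydride, pyridine, DMAP (cat.), CH2Cl2, 0 °C
Reagents that add atoms: acetic anhydride, CC(=O)OC(C)=O
Why: Acylation installs the acetate of the target and removes a free hydroxyl that could anchor the hydrogenation catalyst on the wrong face of C7=C8.

Step 19
Reactants: 28 C10 acetate
Product: 29 ketone saturated at C7–C8 with C8–H cis to C16–H
Conditions: H2 (1 atm), Pt/C, EtOAc, rt
Reagents that add atoms: none
Why: Heterogeneous hydrogenation from the convex face of the cyclopentene, the other face being covered by the six-membered ring and the macrocycle; C12=C13 is screened inside by the ring and outside by the C14 silyl ether and should react more slowly, as hindered trisubstituted olefins do beside cyclopentenes.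

Step 20
Reactants: 29 ketone saturated at C7–C8
Product: 30 C1 methylene compound
Conditions: Zn, CH2Br2, TiCl4, THF/CH2Cl2, 0 °C → rt
Reagents that add atoms: dibromomethane, BrCBr
Why: Lombardo methylenation; the gem-dimetallic reagent is non-basic, so the α-stereocentres C2 and C16 are not epimerised, and it tolerates esters and silyl ethers while reacting with hindered ketones.

Step 21
Reactants: 30 C1 methylene compound
Product: 31 C14 allylic alcohol
Conditions: HF·pyridine, pyridine, THF, 0 °C → rt
Reagents that add atoms: none
Why: Fluoride-mediated desilylation buffered with pyridine leaves the two esters in place, where a basic fluoride source could move them to the free hydroxyl.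

Step 22
Reactants: 31 C14 allylic alcohol
Product: 32 target CNP0415604.1
Conditions: mCPBA (1.05 equiv), NaHCO3, CH2Cl2, −20 → 0 °C
Reagents that add atoms: 3-chloroperbenzoic acid, OOC(=O)c1cccc(Cl)c1
Why: Hydroxyl-assisted peracid epoxidation: only the outer face of the E olefin in the eleven-membered ring is open, and in the conformer that keeps the C13 methyl away from the six-membered ring the C14 hydroxyl lies on that face, which should give the 12S,13S epoxide threo to the hydroxyl; the trisubstituted, hydrogen-bond-assisted olefin should react well before the C1 methylene.

## Compound list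

1 | 3-hydroxy-2H-pyran-2-one | O=C1OC=CC=C1O | starting material
2 | 3-methylcyclopent-2-en-1-one | CC1=CC(=O)CC1 | starting material
3 | endo cycloadduct: 2-oxabicyclo[2.2.2]oct-5-en-3-one (bridgeheads C4 and C1, C1 bearing OH, olefin C2=C3) cis-fused across C5–C16 to a cyclopentanone (C8 ketone); C5 methyl and C16 hydrogen on the side of the lactone bridge | O=C1O[C@H]2C=C[C@]1(O)[C@@H]3C(=O)CC[C@@]32C | intermediate
4 | C1 trimethylsilyl ether of 3 | O=C1O[C@H]2C=C[C@]1(O[Si](C)(C)C)[C@@H]3C(=O)CC[C@@]32C | intermediate
5 | ethyltriphenylphosphonium bromide | CC[P+](c1ccccc1)(c1ccccc1)c1ccccc1.[Br-] | starting material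
6 | ethylidenetriphenylphosphorane | CC=P(c1ccccc1)(c1ccccc1)c1ccccc1 | intermediate (not isolated)
7 | silylated lactone with Z ethylidene at C8 (ethylidene methyl cis to C16) | O=C1O[C@H]2C=C[C@]1(O[Si](C)(C)C)[C@@H]3/C(=C\C)CC[C@@]32C | intermediate
8 | α-hydroxy acid: C1 bearing OH and CO2H, C2=C3, C4 hydroxyl cis to C5 methyl and C16 hydrogen, Z ethylidene at C8 | OC(=O)[C@]1(O)C=C[C@H](O)[C@@]2(C)CC/C(=C/C)[C@@H]12 | intermediate
9 | cis-fused 4-hydroxy enone: C1 ketone, C2=C3, C4 hydroxyl, C5 methyl and C16 hydrogen all cis, Z ethylidene at C8 | O=C1C=C[C@H](O)[C@@]2(C)CC/C(=C/C)[C@@H]12 | intermediate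
10 | C4 propionate of 9 | O=C1C=C[C@H](OC(=O)CC)[C@@]2(C)CC/C(=C/C)[C@@H]12 | intermediate
11 | bromoacetyl bromide | BrCC(=O)Br | starting material
12 | ethanethiol | CCS | starting material
13 | S-ethyl 2-bromoethanethioate | CCSC(=O)CBr | intermediate
14 | lithium C1–C2 enolate of the 2,3-dihydro ketone | [Li]OC1=CC[C@H](OC(=O)CC)[C@@]2(C)CC/C(=C/C)[C@@H]12 | intermediate (not isolated)
15 | C1 ketone carrying CH2C(O)SEt on C2 (2S, cis to C16 hydrogen and C4 propionate), Z ethylidene at C8 | O=C1[C@H](CC(=O)SCC)C[C@H](OC(=O)CC)[C@@]2(C)CC/C(=C/C)[C@@H]12 | intermediate
16 | pent-3-yn-1-ol | CC#CCCO | starting material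
17 | 1-methoxy-4-[(pent-3-yn-1-yloxy)methyl]benzene | CC#CCCOCc1ccc(OC)cc1 | intermediate
18 | chloro[(E)-5-(4-methoxybenzyloxy)pent-2-en-2-yl]zirconocene | C/C(=C\CCOCc1ccc(OC)cc1)[Zr](Cl)(C1C=CC=C1)C1C=CC=C1 | intermediate (not isolated)
19 | 1-{[(3E)-4-iodopent-3-en-1-yl]oxymethyl}-4-methoxybenzene | C/C(I)=C\CCOCc1ccc(OC)cc1 | intermediate
20 | (Z)-5-(4-methoxybenzyloxy)pent-2-en-2-yllithium | [Li]/C(C)=C/CCOCc1ccc(OC)cc1 | intermediate (not isolated)
21 | tributyl[(2E)-5-(4-methoxybenzyloxy)pent-2-en-2-yl]stannane | C/C(=C\CCOCc1ccc(OC)cc1)[Sn](CCCC)(CCCC)CCCC | intermediate
22 | enone: C14 ketone, E C12=C13 with C13 methyl, C10 PMB ether, on the C2 side chain of the bicyclic C1 ketone | O=C1[C@H](CC(=O)/C(C)=C/CCOCc3ccc(OC)cc3)C[C@H](OC(=O)CC)[C@@]2(C)CC/C(=C/C)[C@@H]12 | intermediate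
23 | (14R) allylic alcohol from 22 | O=C1[C@H](C[C@@H](O)/C(C)=C/CCOCc3ccc(OC)cc3)C[C@H](OC(=O)CC)[C@@]2(C)CC/C(=C/C)[C@@H]12 | intermediate
24 | C14 tert-butyldimethylsilyl ether of 23 | O=C1[C@H](C[C@@H](O[Si](C)(C)C(C)(C)C)/C(C)=C/CCOCc3ccc(OC)cc3)C[C@H](OC(=O)CC)[C@@]2(C)CC/C(=C/C)[C@@H]12 | intermediate
25 | C10 primary alcohol | O=C1[C@H](C[C@@H](O[Si](C)(C)C(C)(C)C)/C(C)=C/CCO)C[C@H](OC(=O)CC)[C@@]2(C)CC/C(=C/C)[C@@H]12 | intermediate
26 | C10 aldehyde (β,γ-unsaturated), Z ethylidene at C8 | O=C1[C@H](C[C@@H](O[Si](C)(C)C(C)(C)C)/C(C)=C/CC=O)C[C@H](OC(=O)CC)[C@@]2(C)CC/C(=C/C)[C@@H]12 | intermediate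
27 | tricyclic ene product: eleven-membered ring closed at C9–C10, C7=C8, (9S,10S), C10 hydroxyl, C14 silyl ether, E C12=C13, C1 ketone, C4 propionate | O=C1[C@H]2C[C@H](OC(=O)CC)[C@@]3(C)CC=C([C@H](C)[C@@H](O)C/C=C(\C)[C@H](O[Si](C)(C)C(C)(C)C)C2)[C@@H]13 | intermediate
28 | C10 acetate of 27 | O=C1[C@H]2C[C@H](OC(=O)CC)[C@@]3(C)CC=C([C@H](C)[C@@H](OC(C)=O)C/C=C(\C)[C@H](O[Si](C)(C)C(C)(C)C)C2)[C@@H]13 | intermediate
29 | C7–C8 saturated ketone, C8 hydrogen cis to C16 hydrogen (8S) | O=C1[C@H]2C[C@H](OC(=O)CC)[C@@]3(C)CC[C@@H]([C@H](C)[C@@H](OC(C)=O)C/C=C(\C)[C@H](O[Si](C)(C)C(C)(C)C)C2)[C@@H]13 | intermediate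
30 | C1 methylene compound, C14 silyl ether | C=C1[C@H]2C[C@H](OC(=O)CC)[C@@]3(C)CC[C@@H]([C@H](C)[C@@H](OC(C)=O)C/C=C(\C)[C@H](O[Si](C)(C)C(C)(C)C)C2)[C@@H]13 | intermediate
31 | (14R) allylic alcohol with E C12=C13 (target without the epoxide oxygen) | C=C1[C@H]2C[C@H](OC(=O)CC)[C@@]3(C)CC[C@@H]([C@H](C)[C@@H](OC(C)=O)C/C=C(\C)[C@H](O)C2)[C@@H]13 | intermediate
32 | CNP0415604.1: C4 propionate, C10 acetate, (12S,13S) epoxide, (14R) alcohol, C1 methylene | C=C1[C@H]2C[C@H](OC(=O)CC)[C@@]3(C)CC[C@@H]([C@H](C)[C@@H](OC(C)=O)C[C@@H]4O[C@@]4(C)[C@H](O)C2)[C@@H]13 | target

## Step count and least certain steps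

Total: 22 steps. Longest linear sequence: 18 steps (steps 1–6, 8 and 12–22).

**Step 1 (key step).** The conjugate-addition half of the cycloaddition may be too slow at the fully substituted β-carbon of 2, and the adduct can revert by retro-aldol and retro-Michael cleavage, so conversion may stall. Exo orientation or weak enantiofacial control are the second concern, because the substrate class has not been tried. The fallback activates the dienophile with a removable ester. It sets out from 2 and returns at 3. α-Iodination of 2 (I2, pyridine) would give 2-iodo-3-methylcyclopent-2-en-1-one F1. Carbonylation (CO, Pd(OAc)2, PPh3, Et3N, 2-(trimethylsilyl)ethanol) would give 2-(trimethylsilyl)ethyl 2-methyl-5-oxocyclopent-1-ene-1-carboxylate F2, a doubly activated acceptor. Reaction of F2 with 1 under the same chiral base would give the cycloadduct with the ester on C16 F3. Fluoride (Bu4NF buffered with AcOH) would then cleave the silylethyl ester, and the β-keto acid would lose CO2, with hydrogen entering C16 on the only face the bicycle allows.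

**Step 8.** Proton transfer between enolate 14 and the acidic bromothioester or the product may compete with alkylation. That would shift the enolate toward the conjugated C16 side and erode both the regiochemistry and the configuration at C2. The fallback uses a less acidic electrophile and a different ketone synthesis. It sets out from 10 and returns at 22. Reductive alkylation of 10 with allyl bromoacetate would give the allyl ester F4. Deallylation (Pd(PPh3)4, morpholine) would give the carboxylic acid F5. 1-Chloro-N,N,2-trimethylpropenylamine would convert it under neutral conditions into the acid chloride F6, and a Stille acylation of 21 (Pd2(dba)3, AsPh3, THF) would give enone 22.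

**Step 17.** Ring closure may lose out to oligomerisation, because the ene reaction has a late, highly ordered transition state and the eleven-membered ring is strained. A stepwise cationic course could also remove the C16 hydrogen instead of the C7 hydrogen, and the β,γ-unsaturated aldehyde may isomerise under the Lewis acid. The fallback closes the same bond with a far stronger electrophile. It sets out from 26 and returns at 27. Pinnick oxidation (NaClO2, NaH2PO4, 2-methyl-2-butene) would give the C10 carboxylic acid F7, and 1-chloro-N,N,2-trimethylpropenylamine the C10 acid chloride F8. SnCl4 at −78 °C and high dilution would acylate the ethylidene at C9 with loss of HCl to give the macrocyclic C10 ketone F9. Reduction with (R)-2-methyl-CBS-oxazaborolidine and catecholborane, in which the branched C9 is the large group and the C1 ketone is the more hindered carbonyl, would give 27.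

**Step 19.** Hydrogen may also add to C12=C13, or the catalyst may move C7=C8 into conjugation with the C1 ketone before reducing it, which would erase C16. The fallback reorders the endgame so that the epoxide protects C12=C13 during the hydrogenation. It sets out from 28 and returns at 32. HF·pyridine would give the desilylated allylic alcohol F10. VO(acac)2 with t-BuOOH, which epoxidises only the allylic alcohol, would give the epoxy alcohol that still holds C7=C8, F11. Hydrogenation over Pt/C would give the saturated epoxy ketone F12. Methylenation at low temperature with Cp2Ti(μ-Cl)(μ-CH2)AlMe2 in THF/pyridine, which reacts with ketones before esters, would give 32.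

**Step 22.** The peracid may attack the other face of C12=C13 if the macrocycle prefers the conformer that turns the C13 methyl toward the six-membered ring, and some epoxidation of the C1 methylene may occur. The fallback delivers oxygen to the opposite face by a two-step anti addition and closure. It sets out from 31 and returns at 32. N-Bromosuccinimide in aqueous THF would form the bromonium ion on the accessible face; water opens it at the tertiary C13 from the other side to give the bromohydrin F13. Ag2O in CH2Cl2 would close the epoxide by displacing bromide at C12 with inversion.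

## Further compounds

F1 | step 1 | 2-iodo-3-methylcyclopent-2-en-1-one | CC1=C(I)C(=O)CC1
F2 | step 1 | 2-(trimethylsilyl)ethyl 2-methyl-5-oxocyclopent-1-ene-1-carboxylate | CC1=C(C(=O)OCC[Si](C)(C)C)C(=O)CC1
F3 | step 1 | cycloadduct with the 2-(trimethylsilyl)ethyl ester on C16 | O=C1O[C@H]2C=C[C@]1(O)[C@]3(C(=O)OCC[Si](C)(C)C)C(=O)CC[C@@]32C
F4 | step 8 | allyl ester analogue of 15 | O=C1[C@H](CC(=O)OCC=C)C[C@H](OC(=O)CC)[C@@]2(C)CC/C(=C/C)[C@@H]12
F5 | step 8 | carboxylic acid (C14) from F4 | O=C1[C@H](CC(=O)O)C[C@H](OC(=O)CC)[C@@]2(C)CC/C(=C/C)[C@@H]12
F6 | step 8 | acid chloride (C14) from F5 | O=C1[C@H](CC(=O)Cl)C[C@H](OC(=O)CC)[C@@]2(C)CC/C(=C/C)[C@@H]12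
F7 | step 17 | C10 carboxylic acid from 26 | O=C1[C@H](C[C@@H](O[Si](C)(C)C(C)(C)C)/C(C)=C/CC(=O)O)C[C@H](OC(=O)CC)[C@@]2(C)CC/C(=C/C)[C@@H]12
F8 | step 17 | C10 acid chloride from F7 | O=C1[C@H](C[C@@H](O[Si](C)(C)C(C)(C)C)/C(C)=C/CC(=O)Cl)C[C@H](OC(=O)CC)[C@@]2(C)CC/C(=C/C)[C@@H]12
F9 | step 17 | macrocyclic C10 ketone with C7=C8 | O=C1[C@H]2C[C@H](OC(=O)CC)[C@@]3(C)CC=C([C@H](C)C(=O)C/C=C(\C)[C@H](O[Si](C)(C)C(C)(C)C)C2)[C@@H]13
F10 | step 19 | desilylated C14 allylic alcohol with C7=C8 and C1 ketone | O=C1[C@H]2C[C@H](OC(=O)CC)[C@@]3(C)CC=C([C@H](C)[C@@H](OC(C)=O)C/C=C(\C)[C@H](O)C2)[C@@H]13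
F11 | step 19 | (12S,13S) epoxy alcohol with C7=C8 and C1 ketone | O=C1[C@H]2C[C@H](OC(=O)CC)[C@@]3(C)CC=C([C@H](C)[C@@H](OC(C)=O)C[C@@H]4O[C@@]4(C)[C@H](O)C2)[C@@H]13
F12 | step 19 | saturated epoxy alcohol with C1 ketone | O=C1[C@H]2C[C@H](OC(=O)CC)[C@@]3(C)CC[C@@H]([C@H](C)[C@@H](OC(C)=O)C[C@@H]4O[C@@]4(C)[C@H](O)C2)[C@@H]13
F13 | step 22 | bromohydrin: C12 bromide, C13 and C14 hydroxyls | C=C1[C@H]2C[C@H](OC(=O)CC)[C@@]3(C)CC[C@@H]([C@H](C)[C@@H](OC(C)=O)C[C@@H](Br)[C@@](C)(O)[C@H](O)C2)[C@@H]13
A1 | alternative 1 | fifteen-membered lactone (ester oxygen on C6, C7=C8, acyl α-carbon C9), C1 dioxolane, C4 triethylsilyl ether | O1CCOC12[C@H]3C[C@H](O[Si](CC)(CC)CC)[C@@]4(C)[C@@H](OC(=O)C[C@@H](OCc5ccc(OC)cc5)C/C=C(\C)[C@H](O[Si](C)(C)C(C)(C)C)C3)C=C[C@@H]24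
A2 | alternative 1 | eleven-membered carbocycle with C9 carboxylic acid and C6=C7 olefin | O1CCOC12[C@H]3C[C@H](O[Si](CC)(CC)CC)[C@@]4(C)C=C[C@@H]([C@H](C(=O)O)[C@@H](OCc5ccc(OC)cc5)C/C=C(\C)[C@H](O[Si](C)(C)C(C)(C)C)C3)[C@@H]24
A3 | alternative 2 | thirteen-membered ring with 1-bromovinyl group on C16, C2=C15 olefin and C14 hydroxyl | C=C(Br)[C@H]1[C@@]2(C)[C@@H](OC(=O)CC)C/C=C/C(O)/C(C)=C/C[C@H](OC(C)=O)[C@@H](C)[C@@H]1CC2
A4 | alternative 2 | tricyclic C14 enone with C1 methylene | C=C1[C@H]2C[C@H](OC(=O)CC)[C@@]3(C)CC[C@@H]([C@H](C)[C@@H](OC(C)=O)C/C=C(\C)C(=O)C2)[C@@H]13
A5 | alternative 3 | C10 aldehyde with Z ethylidene at C8 (identical with 26) | O=C1[C@H](C[C@@H](O[Si](C)(C)C(C)(C)C)/C(C)=C/CC=O)C[C@H](OC(=O)CC)[C@@]2(C)CC/C(=C/C)[C@@H]12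
A6 | alternative 3 | macrocyclic C10 alcohol with C7=C8 olefin (identical with 27) | O=C1[C@H]2C[C@H](OC(=O)CC)[C@@]3(C)CC=C([C@H](C)[C@@H](O)C/C=C(\C)[C@H](O[Si](C)(C)C(C)(C)C)C2)[C@@H]13
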